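A small charge of free catalyst turns 16 mM of substrate over within days in the north-west and south-east runs, and dusk and winter are two further flasks on the same charge of substrate:

in all of them: substrate 16 mM
- north-west: free catalyst 0.11 mol%; run made earlier
- south-east: free catalyst 0.14 mol%; run made earlier
- dusk: free catalyst 0.1 mol%; time 20 d
- winter: free catalyst 0.12 mol%; time 20 d

| run | time / d | side product / % | target / % | substrate / % | catalyst intermediate A / % |
|---|---|---|---|---|---|
| north-west | 1.67 | 14.6 | 39.9 | 46.4 | 0.6 |
| north-west | 5.00 | 34.5 | 59.0 | 5.6 | 0.7 |
| north-west | 10.0 | 39.2 | 61.2 | 0 | 0 |
| north-west | 15.0 | 38.4 | 61.9 | 0.4 | 0.6 |
| south-east | 4.00 | 30.3 | 63.4 | 6.3 | 0 |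
| south-east | 8.00 | 32.8 | 66.2 | 0 | 0.2 |
| south-east | 10.0 | 32.7 | 67.4 | 0 | 0.4 |
| south-east | 15.0 | 33.8 | 67.5 | 0 | 0.3 |

(readings scatter by 0.5 percentage points)

- percentages count the substrate that a species holds: one side product counts as two

* which of these there is most of at the end, counted by the substrate in it, dusk (substrate / catalyst intermediate A / side product / target)
* which of these there is most of at the end, counted by the substrate in it, winter (substrate / catalyst intermediate A / side product / target)
* final amount of the leader among these, as a percentage of the substrate charged, in dusk
* final amount of the leader among these, as a percentage of the substrate charged, in winter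

Substrate reads 0 % at 10.0 d in the north-west run and 0 % at 8.00 d in the south-east run, and the later readings stay flat within the scatter, so the question for dusk and winter is the split, or selectivity, between target and side product. The loadings of the two runs stand in a ratio of 1.27, and the last target-to-side ratios, 1.61 and 2.00, stand in a ratio of 1.24, so the split reads as first order in [free catalyst].

A proportion has one constant, the balance loading: the loading at which it puts target and side product level, equal to the loading times side product over target. The last readings give 0.068 mol% in the north-west run and 0.07 mol% in the south-east run, with a mean of 0.069 mol%. The target share is the loading over the loading plus this constant, which gives 59.1 % for dusk and 63.4 % for winter.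

The weak link is that each run rests on one reading. Averaging the plateau readings of each run gives 0.069 mol% and 0.069 mol%, so the reforged balance loading is 0.069 mol%, and this reckoning commits to 59.1 % for dusk and 63.4 % for winter.

The forecast names target for dusk and target for winter, at 59.2 % (57.5 % to 60.8 %) and 63.7 % (62.4 % to 65 %), on a ratio it calls “roughly proportional to loading”; this reckoning stands at 59.1 % and 63.4 %.

Dusk ends at 59.6 % target and winter at 63.6 % target.

    substrate + target → side product (k = 0.810 /M/h)
    catalyst intermediate A → catalyst intermediate B (k = 46.0 /h)
    substrate + free catalyst → catalyst intermediate A (k = 1200 /M/h)
    catalyst intermediate B → free catalyst + target (k = 5000 /h)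

Substrate stands in both the catalytic step and the side step, so it cancels from the ratio of their rates, and that ratio sets [free catalyst] against [target]. Dusk without the step from substrate + target to side product ends at >99.9 % target, which makes that step the main reason for the shortfall. The end shares of dusk read as a balance loading of 0.068 mol%. A neighbour of dusk charged with 0.06 mol% lies below 0.069 mol%, so the rule gives it 46.5 % target, and that flask ends with 52.2 % side product against 47.7 % target.

The numbers in the tables are simulated on assumed constants, noise included.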